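**Retrosynthetic overview**

1. Gnetumontanin B ⇒ its octamethyl ether (global O‑demethylation) ⇒ an open‑chain bis‑carbinol by cutting O1–C2 and O1'–C2'. The strategy rests on C2 (dihydrofuran O1–C2–C3 fused to the styryl‑bearing ring A) and C2' (dihydrofuran O1'–C2'–C3' fused to the central ring M): both are benzylic carbons carrying a 2,4‑dioxygenated aryl group (ring M on C2, ring E on C2'), so they ionise easily beside the fixed C3 and C3' centres.
2. Bis‑carbinol ⇒ C2–C7' bond from the aryl‑cerium reagent of the lower half (ring M bromide) and the (S)‑diarylacetaldehyde of the upper half; lower half ⇒ ring E aryl‑cerium reagent and a second (S)‑diarylacetaldehyde.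
3. Both aldehydes ⇒ periodate cleavage of 3,3‑diarylpropane‑1,2‑diols ⇒ copper‑catalysed, invertive opening of one (2S,3S)‑epoxy alcohol (Sharpless epoxidation of 3,5‑dimethoxycinnamyl alcohol) at its benzylic C3 by the 2,6‑dioxygenated arylmagnesium reagents of ring A (a stilbene) and of ring M; this sets C3 and C3'.
4. Ring order: no ring is closed before the key step. Both dihydrofuran rings (on ring A and on ring M) close together in one acid treatment; the three phenols it needs travel as SEM ethers, which fluoride removes without acid.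

Key step: step 13

Remark on the chemistry: the carbinol centres made in steps 10 and 11 form as epimer mixtures, are drawn as one epimer and are erased in step 13. SEM = 2‑(trimethylsilyl)ethoxymethyl. 2‑Bromo‑5‑methoxyphenol and diethyl (4‑methoxybenzyl)phosphonate are taken as purchased.

**Route**

Step 1
Reactants: 1 (E)-3,5-dimethoxycinnamic acid
Product: 3 (E)-3-(3,5-dimethoxyphenyl)prop-2-en-1-ol, via mixed carbonic anhydride 2 (not isolated)
Conditions: ClCO2Et, Et3N, THF, −10 °C; then NaBH4, THF/H2O, 0 °C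
Reagents that add atoms: none
Why: Activation as the mixed carbonic anhydride followed by borohydride reduction (mixed‑anhydride reduction) should reduce only the acyl carbon, so the (E)-alkene is kept and the allylic alcohol needed for directed epoxidation is obtained.

Step 2
Reactants: 3 (E)-3-(3,5-dimethoxyphenyl)prop-2-en-1-ol
Product: 4 [(2S,3S)-3-(3,5-dimethoxyphenyl)oxiran-2-yl]methanol
Conditions: Ti(OiPr)4 (10 mol%), L-(+)-diisopropyl tartrate (12 mol%), t-BuOOH, 4 Å molecular sieves, CH2Cl2, −20 °C
Reagents that add atoms: tert-butyl hydroperoxide, CC(C)(C)OO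
Why: Sharpless asymmetric epoxidation of an (E)-allylic alcohol with the L-(+)-tartrate ligand should deliver oxygen to the alkene face that gives the (2S,3S)-epoxy alcohol, which fixes the absolute configuration later carried by both C3 and C3'.

Step 3
Reactants: 5 3,5-dihydroxybenzaldehyde
Product: 6 3,5-bis{[2-(trimethylsilyl)ethoxy]methoxy}benzaldehyde
Conditions: SEMCl, i-Pr2NEt, CH2Cl2, 0 °C → rt
Reagents that add atoms: 2-(trimethylsilyl)ethoxymethyl chloride (SEMCl), C[Si](C)(C)CCOCCl
Why: O‑Alkylation of both phenols (Williamson‑type etherification) should give acetal ethers that survive strong bases and organometallic reagents, direct ortho‑metalation and can later be removed by fluoride without acid.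

Step 4
Reactants: 6 3,5-bis{[2-(trimethylsilyl)ethoxy]methoxy}benzaldehyde; 7 diethyl (4-methoxybenzyl)phosphonate
Product: 8 (E)-1-methoxy-4-(3,5-bis{[2-(trimethylsilyl)ethoxy]methoxy}styryl)benzene
Conditions: KOtBu, THF, 0 °C → rt
Reagents that add atoms: none
Why: Horner–Wadsworth–Emmons olefination of the aryl aldehyde with the benzylic phosphonate anion should give the (E)-stilbene, because the oxaphosphetane leading to the trans alkene is favoured for benzyl phosphonates.

Step 5
Reactants: 8 (E)-1-methoxy-4-(3,5-bis{[2-(trimethylsilyl)ethoxy]methoxy}styryl)benzene; 4 [(2S,3S)-3-(3,5-dimethoxyphenyl)oxiran-2-yl]methanol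
Product: 11 (2R,3S)-3-(3,5-dimethoxyphenyl)-3-{4-[(E)-4-methoxystyryl]-2,6-bis(SEM-oxy)phenyl}propane-1,2-diol, via aryllithium 9 (not isolated), via arylmagnesium bromide 10 (not isolated)
Conditions: 8 (2.5 equiv), lithium 2,2,6,6-tetramethylpiperidide (LiTMP), THF, −78 → 0 °C; MgBr2·OEt2, −78 °C; CuI (10 mol%), then 4, −30 → 0 °C
Reagents that add atoms: none
Why: Directed ortho‑metalation by the non‑nucleophilic amide should remove the proton flanked by the two OSEM groups without carbolithiation of the stilbene, and after transmetalation to magnesium the copper‑catalysed SN2 opening of the epoxy alcohol at its benzylic C3 should proceed with inversion, so that the (3S)-epoxide carbon becomes the (3S)-diarylmethine centre that is the future C3.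

Step 6
Reactants: 11 (2R,3S)-3-(3,5-dimethoxyphenyl)-3-{4-[(E)-4-methoxystyryl]-2,6-bis(SEM-oxy)phenyl}propane-1,2-diol
Product: 12 (2S)-2-(3,5-dimethoxyphenyl)-2-{4-[(E)-4-methoxystyryl]-2,6-bis(SEM-oxy)phenyl}acetaldehyde
Conditions: NaIO4, THF/pH 7 phosphate buffer, 0 °C; crude product dried and used at once
Reagents that add atoms: none
Why: Periodate glycol cleavage (Malaprade reaction) under buffered neutral conditions should excise C1 as formaldehyde and leave the adjacent diarylmethine centre untouched, the aldehyde being used at once because 2,2‑diarylacetaldehydes enolise easily.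

Step 7
Reactants: 13 2-bromo-5-methoxyphenol
Product: 14 1-bromo-4-methoxy-2-{[2-(trimethylsilyl)ethoxy]methoxy}benzene
Conditions: SEMCl, i-Pr2NEt, CH2Cl2, 0 °C → rt
Reagents that add atoms: 2-(trimethylsilyl)ethoxymethyl chloride (SEMCl), C[Si](C)(C)CCOCCl
Why: The same Williamson‑type etherification as in step 3 should give the ring M building block in which bromine already sits ortho to the protected oxygen and para to the methoxy group, the future C7'.

Step 8
Reactants: 14 1-bromo-4-methoxy-2-{[2-(trimethylsilyl)ethoxy]methoxy}benzene; 4 [(2S,3S)-3-(3,5-dimethoxyphenyl)oxiran-2-yl]methanol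
Product: 17 (2R,3S)-3-[3-bromo-6-methoxy-2-(SEM-oxy)phenyl]-3-(3,5-dimethoxyphenyl)propane-1,2-diol, via aryllithium 15 (not isolated), via arylmagnesium bromide 16 (not isolated)
Conditions: 14 (2.5 equiv), LiTMP, THF, −78 °C; MgBr2·OEt2, −78 °C; CuI (10 mol%), then 4, −30 → 0 °C
Reagents that add atoms: none
Why: The amide base should remove the most acidic ring proton, the one between OSEM and OMe, without bromine–lithium exchange, and the magnesium/copper sequence of step 5 should then open the epoxide at C3 with inversion (directed ortho‑metalation, copper‑catalysed epoxide opening) to set the future C3' in the same (S) sense while the aryl bromide is kept.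

Step 9
Reactants: 17 (2R,3S)-3-[3-bromo-6-methoxy-2-(SEM-oxy)phenyl]-3-(3,5-dimethoxyphenyl)propane-1,2-diol
Product: 18 (2S)-2-[3-bromo-6-methoxy-2-(SEM-oxy)phenyl]-2-(3,5-dimethoxyphenyl)acetaldehyde
Conditions: NaIO4, THF/pH 7 phosphate buffer, 0 °C; crude product dried and used at once
Reagents that add atoms: none
Why: Malaprade cleavage as in step 6 should give the second (S)-diarylacetaldehyde without touching its α‑centre.

Step 10
Reactants: 18 (2S)-2-[3-bromo-6-methoxy-2-(SEM-oxy)phenyl]-2-(3,5-dimethoxyphenyl)acetaldehyde; 19 1-bromo-2,4-dimethoxybenzene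
Product: 22 (2S)-2-[3-bromo-6-methoxy-2-(SEM-oxy)phenyl]-1-(2,4-dimethoxyphenyl)-2-(3,5-dimethoxyphenyl)ethan-1-ol (C1 epimers), via 2,4-dimethoxyphenyllithium 20 (not isolated), via arylcerium dichloride 21 (not isolated)
Conditions: 19 (1.5 equiv), n-BuLi, THF, −78 °C; CeCl3, −78 °C; then 18, −78 °C
Reagents that add atoms: none
Why: Bromine–lithium exchange and transmetalation to the weakly basic organocerium reagent should allow 1,2‑addition to the enolisable aldehyde at −78 °C without loss of the α‑centre and without exchange at the ring M bromide, and the new carbinol centre needs no control because it is erased in step 13.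

Step 11
Reactants: 22 (2S)-2-[3-bromo-6-methoxy-2-(SEM-oxy)phenyl]-1-(2,4-dimethoxyphenyl)-2-(3,5-dimethoxyphenyl)ethan-1-ol; 12 (2S)-2-(3,5-dimethoxyphenyl)-2-{4-[(E)-4-methoxystyryl]-2,6-bis(SEM-oxy)phenyl}acetaldehyde
Product: 25 tris-SEM-protected open-chain bis-carbinol (C2 and C2' epimers), via dilithio species 23 (not isolated), via arylcerium alkoxide 24 (not isolated)
Conditions: 22, n-BuLi (2.1 equiv), THF, −78 °C; CeCl3, −78 °C; then 12 (1.2 equiv), −78 °C
Reagents that add atoms: none
Why: The first equivalent of n-BuLi should form the lithium alkoxide and the second should effect bromine–lithium exchange on ring M ortho to OSEM, after which the derived organocerium reagent should add to the hindered, enolisable aldehyde without deprotonating it and so form the C2–C7' bond, the new carbinol centre again needing no control.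

Step 12
Reactants: 25 tris-SEM-protected open-chain bis-carbinol
Product: 26 open-chain bis-carbinol with free ring A 2,6-hydroxyls and free ring M C7a' hydroxyl (C2 and C2' epimers)
Conditions: Bu4NF, ethylenediamine, THF/DMPU, 60 °C, under argon
Reagents that add atoms: none
Why: Fluoride should attack silicon of each SEM group and fragment it to Me3SiF, ethene and formaldehyde (trapped by ethylenediamine), which frees the three phenols under basic conditions in which the acid‑labile carbinols cannot ionise (fluoride‑induced SEM cleavage).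

Step 13
Reactants: 26 open-chain bis-carbinol with free ring A 2,6-hydroxyls and free ring M C7a' hydroxyl
Product: 27 gnetumontanin B octamethyl ether with free ring A C4 hydroxyl
Conditions: CF3CO2H (2% v/v), CH2Cl2 (0.005 M), 0 °C → rt
Reagents that add atoms: none
Why: CF3CO2H protonates both benzylic hydroxyls and loss of water gives cations at C2 and C2' that are delocalised into ring M (ortho hydroxyl, para methoxy) and into ring E (2,4-dimethoxy), that is, protonated quinone methides in which the carbinol configurations are erased. The closest known reaction type is the acid‑mediated cyclodehydration of 2‑hydroxyaryl benzylic alcohols through ortho‑ or para‑quinone methide cations to trans‑2,3‑diaryl‑2,3‑dihydrobenzofurans. Each ring closes by 5‑exo‑trig attack of a phenol oxygen on the cationic carbon: a ring A hydroxyl on C2 forms O1–C2, and the ring M C7a' hydroxyl on C2' forms O1'–C2'. C2 and C2' are set under thermodynamic control, because ring closure is reversible in the acid and each ring settles in the trans arrangement that places its C2 (C2') aryl group anti to the aryl group on the fixed (S)-configured C3 (C3'), giving (2S,3S,2'S,3'S). The step needs constitutional selectivity and trans selectivity at both rings; the first is secured by the equivalence of the two ring A hydroxyls, by the methyl ether on ring M C4' (only the C7a' hydroxyl is free) and by the fact that every other intramolecular capture would need a four‑membered or bridged ring, the second by the reversibility. High dilution keeps the cations from intermolecular Friedel–Crafts reactions with the electron‑rich rings.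

Step 14
Reactants: 27 gnetumontanin B octamethyl ether with free ring A C4 hydroxyl
Product: 28 gnetumontanin B
Conditions: BBr3 (20 equiv), CH2Cl2, −78 °C → rt; quench at −78 °C with MeOH, then cold aq. NaHCO3
Reagents that add atoms: none
Why: Exhaustive Lewis‑acid ether cleavage, in which excess BBr3 should complex every ether oxygen and bromide should remove the eight methyl groups by SN2, while the boron‑complexed rings M and E are poor cation stabilisers so that the benzylic C2–O1 and C2'–O1' bonds should persist, and the cold buffered quench limits acid contact of the free polyphenol so that no stereocentre is touched.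

**Compound list**

1 | (E)-3,5-dimethoxycinnamic acid | COc1cc(/C=C/C(=O)O)cc(OC)c1 | starting material
2 | (E)-3,5-dimethoxycinnamic ethyl carbonic anhydride | CCOC(=O)OC(=O)/C=C/c1cc(OC)cc(OC)c1 | intermediate
3 | (E)-3-(3,5-dimethoxyphenyl)prop-2-en-1-ol | OC/C=C/c1cc(OC)cc(OC)c1 | intermediate
4 | [(2S,3S)-3-(3,5-dimethoxyphenyl)oxiran-2-yl]methanol | OC[C@@H]1O[C@H]1c1cc(OC)cc(OC)c1 | intermediate
5 | 3,5-dihydroxybenzaldehyde | O=Cc1cc(O)cc(O)c1 | starting material
6 | 3,5-bis{[2-(trimethylsilyl)ethoxy]methoxy}benzaldehyde | O=Cc1cc(OCOCC[Si](C)(C)C)cc(OCOCC[Si](C)(C)C)c1 | intermediate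
7 | diethyl (4-methoxybenzyl)phosphonate | CCOP(=O)(OCC)Cc1ccc(OC)cc1 | starting material
8 | (E)-1-methoxy-4-(3,5-bis{[2-(trimethylsilyl)ethoxy]methoxy}styryl)benzene | COc1ccc(/C=C/c2cc(OCOCC[Si](C)(C)C)cc(OCOCC[Si](C)(C)C)c2)cc1 | intermediate
9 | aryllithium of 8 (lithium between the two OSEM groups) | COc1ccc(/C=C/c2cc(OCOCC[Si](C)(C)C)c([Li])c(OCOCC[Si](C)(C)C)c2)cc1 | intermediate
10 | arylmagnesium bromide of 8 | COc1ccc(/C=C/c2cc(OCOCC[Si](C)(C)C)c([Mg]Br)c(OCOCC[Si](C)(C)C)c2)cc1 | intermediate
11 | (2R,3S)-3-(3,5-dimethoxyphenyl)-3-{4-[(E)-4-methoxystyryl]-2,6-bis(SEM-oxy)phenyl}propane-1,2-diol | OC[C@H](O)[C@H](c1c(OCOCC[Si](C)(C)C)cc(/C=C/c2ccc(OC)cc2)cc1OCOCC[Si](C)(C)C)c1cc(OC)cc(OC)c1 | intermediate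
12 | (2S)-2-(3,5-dimethoxyphenyl)-2-{4-[(E)-4-methoxystyryl]-2,6-bis(SEM-oxy)phenyl}acetaldehyde | O=C[C@H](c1c(OCOCC[Si](C)(C)C)cc(/C=C/c2ccc(OC)cc2)cc1OCOCC[Si](C)(C)C)c1cc(OC)cc(OC)c1 | intermediate
13 | 2-bromo-5-methoxyphenol | COc1ccc(Br)c(O)c1 | starting material
14 | 1-bromo-4-methoxy-2-{[2-(trimethylsilyl)ethoxy]methoxy}benzene | COc1ccc(Br)c(OCOCC[Si](C)(C)C)c1 | intermediate
15 | aryllithium of 14 (lithium between OSEM and OMe) | COc1ccc(Br)c(OCOCC[Si](C)(C)C)c1[Li] | intermediate
16 | arylmagnesium bromide of 14 | COc1ccc(Br)c(OCOCC[Si](C)(C)C)c1[Mg]Br | intermediate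
17 | (2R,3S)-3-[3-bromo-6-methoxy-2-(SEM-oxy)phenyl]-3-(3,5-dimethoxyphenyl)propane-1,2-diol | OC[C@H](O)[C@H](c1c(OC)ccc(Br)c1OCOCC[Si](C)(C)C)c1cc(OC)cc(OC)c1 | intermediate
18 | (2S)-2-[3-bromo-6-methoxy-2-(SEM-oxy)phenyl]-2-(3,5-dimethoxyphenyl)acetaldehyde | O=C[C@H](c1c(OC)ccc(Br)c1OCOCC[Si](C)(C)C)c1cc(OC)cc(OC)c1 | intermediate
19 | 1-bromo-2,4-dimethoxybenzene | COc1ccc(Br)c(OC)c1 | starting material
20 | 2,4-dimethoxyphenyllithium | COc1ccc([Li])c(OC)c1 | intermediate
21 | (2,4-dimethoxyphenyl)cerium dichloride | COc1ccc([Ce](Cl)Cl)c(OC)c1 | intermediate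
22 | (2S)-2-[3-bromo-6-methoxy-2-(SEM-oxy)phenyl]-1-(2,4-dimethoxyphenyl)-2-(3,5-dimethoxyphenyl)ethan-1-ol, C1 epimers, (1S,2S) drawn | COc1ccc(Br)c(OCOCC[Si](C)(C)C)c1[C@H](c1cc(OC)cc(OC)c1)[C@H](O)c1ccc(OC)cc1OC | intermediate
23 | O,C-dilithio derivative of 22 (lithium alkoxide, aryllithium at the former C–Br) | COc1ccc([Li])c(OCOCC[Si](C)(C)C)c1[C@H](c1cc(OC)cc(OC)c1)[C@H](O[Li])c1ccc(OC)cc1OC | intermediate
24 | arylcerium dichloride of 22 (lithium alkoxide) | COc1ccc([Ce](Cl)Cl)c(OCOCC[Si](C)(C)C)c1[C@H](c1cc(OC)cc(OC)c1)[C@H](O[Li])c1ccc(OC)cc1OC | intermediate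
25 | tris-SEM-protected open-chain bis-carbinol, C3 and C3' (S), carbinol epimers, one drawn | COc1ccc(/C=C/c2cc(OCOCC[Si](C)(C)C)c([C@H](c3cc(OC)cc(OC)c3)[C@H](O)c3ccc(OC)c([C@H](c4cc(OC)cc(OC)c4)[C@H](O)c4ccc(OC)cc4OC)c3OCOCC[Si](C)(C)C)c(OCOCC[Si](C)(C)C)c2)cc1 | intermediate
26 | open-chain bis-carbinol with three free phenols, C3 and C3' (S), carbinol epimers, one drawn | COc1ccc(/C=C/c2cc(O)c([C@H](c3cc(OC)cc(OC)c3)[C@H](O)c3ccc(OC)c([C@H](c4cc(OC)cc(OC)c4)[C@H](O)c4ccc(OC)cc4OC)c3O)c(O)c2)cc1 | intermediate
27 | gnetumontanin B octamethyl ether with free ring A C4 hydroxyl, (2S,3S,2'S,3'S) | COc1ccc(/C=C/c2cc(O)c3c(c2)O[C@H](c2ccc(OC)c4c2O[C@H](c2ccc(OC)cc2OC)[C@H]4c2cc(OC)cc(OC)c2)[C@H]3c2cc(OC)cc(OC)c2)cc1 | intermediate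
28 | gnetumontanin B | Oc1ccc(/C=C/c2cc(O)c3c(c2)O[C@H](c2ccc(O)c4c2O[C@H](c2ccc(O)cc2O)[C@H]4c2cc(O)cc(O)c2)[C@H]3c2cc(O)cc(O)c2)cc1 | target

**Step count and risks**

Total step count: 14. Longest linear sequence: 9 steps (steps 1, 2, 8, 9, 10, 11, 12, 13, 14).

Most likely to fail, first: step 13. With two cations to be handled in one molecule, a 1,2‑hydride shift from C3 or C3' to the neighbouring cation followed by proton loss would give aromatised or olefinic products and destroy a fixed centre, and trans equilibration of one ring may be incomplete while the other ring is still opening and closing. The fallback closes the rings one after the other; it sets out from 22 and comes back at 27. Bu4NF frees the ring M phenol of 22 to give the bromo phenol carbinol F1. CF3CO2H in CH2Cl2 then closes the lower ring alone to the trans‑7‑bromo‑2,3‑dihydrobenzofuran F2, on a small substrate where acid strength and time can be tuned. Bromine–lithium exchange with n-BuLi at −78 °C gives the aryllithium F3, CeCl3 converts it into the arylcerium reagent F4, and this adds to aldehyde 12 to give the mono‑carbinol F5, now without a free alkoxide in the nucleophile. Bu4NF removes the two SEM groups to give the diol carbinol F6, and CF3CO2H closes the upper ring, through a single cation, to 27.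

Second: step 14. Once the oxygens of rings E and M are free, acid released in the quench could re‑ionise C2'–O1' and let the lower ring re‑close on the newly freed ring M C4' oxygen (constitutional scrambling), and the free polyphenol may degrade on acidic work‑up and chromatography. The fallback never liberates the polyphenol in acid; it sets out from 27 and comes back at 28. After the BBr3 treatment the aryloxyborane mixture is quenched at −78 °C with pyridine/MeOH, concentrated and acetylated (Ac2O, pyridine, DMAP) to gnetumontanin B nonaacetate F7. In F7 every aryl oxygen is an ester and no ring can ionise. F7 is purified on silica and unmasked by methanolysis with K2CO3 in degassed MeOH at 0 °C to give 28.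

Third: step 5 (step 8 shares the risk). Transfer of the di‑ortho‑substituted aryl group from copper to the epoxide may be slow, so that MgBr2‑induced rearrangement of the epoxide or attack at C2 competes. The fallback makes the same C3–aryl bond by auxiliary‑controlled conjugate addition to a more reactive acceptor whose regiochemistry is fixed by its structure; it sets out from 1 and 8 and comes back at 12. Acid 1 is converted through its pivalic mixed anhydride (pivaloyl chloride, Et3N, LiCl) with (S)-4-phenyl-1,3-oxazolidin-2-one into the cinnamoyl imide F8. Arylmagnesium bromide 10, made from 8 as in step 5, adds in the presence of CuBr·SMe2 to the β‑carbon of the chelated imide anti to the auxiliary phenyl group, giving the (3S)-diarylpropanoyl imide F9. Enolisation with NaN(SiMe3)2 and oxidation with 2-(phenylsulfonyl)-3-phenyloxaziridine gives the α‑hydroxy imide F10. LiBH4 releases the auxiliary and gives the (2S,3S)-diol F11, the C2 epimer of 11, which NaIO4 cleaves to 12.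

**Further compounds**

F1 | step 13 | (2S)-2-(3-bromo-2-hydroxy-6-methoxyphenyl)-1-(2,4-dimethoxyphenyl)-2-(3,5-dimethoxyphenyl)ethan-1-ol, C1 epimers, one drawn | COc1ccc(Br)c(O)c1[C@H](c1cc(OC)cc(OC)c1)[C@H](O)c1ccc(OC)cc1OC
F2 | step 13 | (2S,3S)-7-bromo-2-(2,4-dimethoxyphenyl)-3-(3,5-dimethoxyphenyl)-4-methoxy-2,3-dihydro-1-benzofuran | Brc1ccc(OC)c2c1O[C@H](c1ccc(OC)cc1OC)[C@H]2c1cc(OC)cc(OC)c1
F3 | step 13 | 7-lithio derivative of F2 | [Li]c1ccc(OC)c2c1O[C@H](c1ccc(OC)cc1OC)[C@H]2c1cc(OC)cc(OC)c1
F4 | step 13 | 7-(dichlorocerio) derivative of F2 | Cl[Ce](Cl)c1ccc(OC)c2c1O[C@H](c1ccc(OC)cc1OC)[C@H]2c1cc(OC)cc(OC)c1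
F5 | step 13 | mono-carbinol with closed lower ring and bis-SEM-protected ring A, C2 epimers, one drawn | COc1ccc(/C=C/c2cc(OCOCC[Si](C)(C)C)c([C@H](c3cc(OC)cc(OC)c3)[C@H](O)c3ccc(OC)c4c3O[C@H](c3ccc(OC)cc3OC)[C@H]4c3cc(OC)cc(OC)c3)c(OCOCC[Si](C)(C)C)c2)cc1
F6 | step 13 | mono-carbinol with closed lower ring and free ring A 2,6-hydroxyls, C2 epimers, one drawn | COc1ccc(/C=C/c2cc(O)c([C@H](c3cc(OC)cc(OC)c3)[C@H](O)c3ccc(OC)c4c3O[C@H](c3ccc(OC)cc3OC)[C@H]4c3cc(OC)cc(OC)c3)c(O)c2)cc1
F7 | step 14 | gnetumontanin B nonaacetate | CC(=O)Oc1ccc(/C=C/c2cc(OC(C)=O)c3c(c2)O[C@H](c2ccc(OC(C)=O)c4c2O[C@H](c2ccc(OC(C)=O)cc2OC(C)=O)[C@H]4c2cc(OC(C)=O)cc(OC(C)=O)c2)[C@H]3c2cc(OC(C)=O)cc(OC(C)=O)c2)cc1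
F8 | step 5 | (4S)-3-[(E)-3-(3,5-dimethoxyphenyl)prop-2-enoyl]-4-phenyl-1,3-oxazolidin-2-one | COc1cc(/C=C/C(=O)N2C(=O)OC[C@@H]2c2ccccc2)cc(OC)c1
F9 | step 5 | (4S)-3-[(3S)-3-(3,5-dimethoxyphenyl)-3-{4-[(E)-4-methoxystyryl]-2,6-bis(SEM-oxy)phenyl}propanoyl]-4-phenyl-1,3-oxazolidin-2-one | O=C(C[C@H](c1c(OCOCC[Si](C)(C)C)cc(/C=C/c2ccc(OC)cc2)cc1OCOCC[Si](C)(C)C)c1cc(OC)cc(OC)c1)N1C(=O)OC[C@@H]1c1ccccc1
F10 | step 5 | (4S)-3-[(2S,3S)-2-hydroxy-3-(3,5-dimethoxyphenyl)-3-{4-[(E)-4-methoxystyryl]-2,6-bis(SEM-oxy)phenyl}propanoyl]-4-phenyl-1,3-oxazolidin-2-one | O=C([C@@H](O)[C@H](c1c(OCOCC[Si](C)(C)C)cc(/C=C/c2ccc(OC)cc2)cc1OCOCC[Si](C)(C)C)c1cc(OC)cc(OC)c1)N1C(=O)OC[C@@H]1c1ccccc1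
F11 | step 5 | (2S,3S)-3-(3,5-dimethoxyphenyl)-3-{4-[(E)-4-methoxystyryl]-2,6-bis(SEM-oxy)phenyl}propane-1,2-diol | OC[C@@H](O)[C@H](c1c(OCOCC[Si](C)(C)C)cc(/C=C/c2ccc(OC)cc2)cc1OCOCC[Si](C)(C)C)c1cc(OC)cc(OC)c1
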